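**Retrosynthetic overview**

- Feature: rings A and B form a trans-decalin whose contiguous centres C4 (axial CH3, equatorial CH2OAc), C5, C10 and C9 (equatorial side chain) sit next to the exocyclic C8=C17 alkene. This is the pattern a chair–chair folded polyene gives when an allylsilane ends the cascade at C8.
- The late steps only adjust functional groups (C18 acetate, C15 acid, removal of the C3 oxygen). Before them, C4–C5 and C9–C10 are cut together: ring A closes first and ring B second, in one cationic cascade from an acyclic epoxy allylsilane.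
- The acyclic precursor is cut at C9–C11 (Negishi coupling with an alkylzinc from methyl hydrogen (R)-3-methylglutarate, the source of C13), at C8–C17 (silylmethylcupration of a terminal alkyne) and at C6–C7 (propargylation of an epoxygeranyl bromide).
- The epoxide, the single induced stereocentre, comes from Sharpless epoxidation of 8-hydroxygeranyl acetate.

Key step: step 12

Remark: labdane numbering is used for all intermediates; the target SMILES is read as the normal-series labd-8(17)-ene (5α-H, 9α-H, 10β-CH3) with 4α-CH2OAc (C18), 4β-CH3 (C19) and 13R.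

**Step 1**
Reactants: 1 geranyl acetate, (2E)-3,7-dimethylocta-2,6-dien-1-yl acetate
Product: 2 (2E,6E)-8-hydroxy-3,7-dimethylocta-2,6-dien-1-yl acetate (8-hydroxygeranyl acetate)
Conditions: SeO2 (cat.), t-BuOOH, salicylic acid (cat.), CH2Cl2, rt
Reagents that add atoms: tert-butyl hydroperoxide, CC(C)(C)OO
Why: Catalytic SeO2 allylic oxidation (ene reaction, then [2,3]-sigmatropic shift, re-oxidation by t-BuOOH) should attack the (E)-methyl group of the electron-rich terminal alkene, the C2=C3 alkene being deactivated by its allylic acetate, and so give the (E)-allylic alcohol that later becomes C18.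

**Step 2**
Reactants: 2 8-hydroxygeranyl acetate
Product: 3 (2E)-5-[(2S,3S)-3-(hydroxymethyl)-3-methyloxiran-2-yl]-3-methylpent-2-en-1-yl acetate
Conditions: Ti(OiPr)4 (cat.), L-(+)-diethyl tartrate (cat.), t-BuOOH, 4 Å MS, CH2Cl2, −20 °C
Reagents that add atoms: tert-butyl hydroperoxide, CC(C)(C)OO
Why: Katsuki–Sharpless asymmetric epoxidation touches only the alkene of the allylic alcohol, and with the L-(+)-tartrate ligand oxygen should enter on the face that gives the (2S,3S)-epoxy alcohol, which sets C3 (the only induced stereocentre of the route) and, because the alkene is E, fixes CH2O trans and CH3 cis to the chain on C4.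

**Step 3**
Reactants: 3 epoxy alcohol
Product: 4 (2E)-5-[(2S,3S)-3-({[tert-butyl(diphenyl)silyl]oxy}methyl)-3-methyloxiran-2-yl]-3-methylpent-2-en-1-yl acetate
Conditions: t-BuPh2SiCl, imidazole, DMF, 0 °C → rt
Reagents that add atoms: tert-butyl(chloro)diphenylsilane, CC(C)(C)[Si](Cl)(c1ccccc1)c1ccccc1
Why: Imidazole-promoted silylation of the primary alcohol gives a bulky, non-participating ether that blocks Payne rearrangement and survives every later step up to fluoride treatment.

**Step 4**
Reactants: 4 silyl ether acetate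
Product: 5 (2E)-5-[(2S,3S)-3-({[tert-butyl(diphenyl)silyl]oxy}methyl)-3-methyloxiran-2-yl]-3-methylpent-2-en-1-ol
Conditions: K2CO3, MeOH, 0 °C → rt
Reagents that add atoms: none
Why: K2CO3-catalysed transesterification with methanol removes the acetate, while the trisubstituted epoxide and the tert-butyldiphenylsilyl ether are stable to mild base.

**Step 5**
Reactants: 5 allylic alcohol
Product: 7 tert-butyl({(2S,3S)-3-[(3E)-5-bromo-3-methylpent-3-en-1-yl]-2-methyloxiran-2-yl}methoxy)diphenylsilane, via allylic mesylate 6 (not isolated)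
Conditions: MsCl, Et3N, THF, −40 °C; then LiBr, THF, −40 → 0 °C
Reagents that add atoms: lithium bromide, [Li+].[Br-]
Why: Mesylation and in situ SN2 displacement by bromide (Finkelstein-type) under non-acidic conditions convert the primary allylic alcohol into the bromide without allylic transposition or epoxide opening.

**Step 6**
Reactants: 7 allylic bromide; 8 1-(trimethylsilyl)propyne
Product: 10 tert-butyl({(2S,3S)-2-methyl-3-[(3E)-3-methyl-8-(trimethylsilyl)oct-3-en-7-yn-1-yl]oxiran-2-yl}methoxy)diphenylsilane, via 3-(trimethylsilyl)propargyllithium 9 (not isolated)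
Conditions: 8, n-BuLi, THF, −78 → −20 °C; then 7, THF, −78 °C
Reagents that add atoms: none
Why: SN2 alkylation of the propargylic carbanion of the silyl-capped propyne at the primary allylic bromide forms C6–C7 at −78 °C, the silyl cap suppressing allenyl coupling and the low temperature sparing the epoxide.

**Step 7**
Reactants: 10 silylated enyne
Product: 11 tert-butyl({(2S,3S)-2-methyl-3-[(3E)-3-methyloct-3-en-7-yn-1-yl]oxiran-2-yl}methoxy)diphenylsilane
Conditions: K2CO3, MeOH, rt
Reagents that add atoms: none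
Why: Base-catalysed methanolysis cleaves only the C(sp)–Si bond, the hindered silyl ether and the epoxide being inert.

**Step 8**
Reactants: 11 terminal alkyne; 12 (trimethylsilyl)methylmagnesium chloride
Product: 15 tert-butyl({(2S,3S)-3-[(3E,7Z)-8-iodo-3-methyl-7-[(trimethylsilyl)methyl]octa-3,7-dien-1-yl]-2-methyloxiran-2-yl}methoxy)diphenylsilane, via (trimethylsilyl)methylcopper 13 (not isolated), via alkenylcopper 14 (not isolated)
Conditions: 12, CuBr·SMe2, THF–Et2O, −40 °C; then 11, −20 → 0 °C; then I2, THF, −78 → 0 °C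
Reagents that add atoms: iodine, II
Why: Normant-type syn-carbocupration puts CH2SiMe3 on the substituted alkyne carbon (C8) and copper on C9 from the same face, and iodinolysis of the C–Cu bond with retention then gives the (Z)-iodide in which C17 and the future C11 are cis, as the chair folding of the key step requires; the organocopper–magnesium halide reagent is too weakly nucleophilic to open the hindered epoxide at or below 0 °C.

**Step 9**
Reactants: 16 methyl hydrogen (R)-3-methylglutarate
Product: 17 methyl (R)-5-hydroxy-3-methylpentanoate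
Conditions: BH3·SMe2, THF, −10 °C → rt; MeOH quench
Reagents that add atoms: none
Why: Borane reduces the carboxylic acid (via an acyloxyborane) much faster than the methyl ester, so the half ester gives the hydroxy ester with the C13 stereocentre untouched.

**Step 10**
Reactants: 17 hydroxy ester
Product: 18 methyl (S)-5-iodo-3-methylpentanoate (same spatial arrangement; the descriptor changes with the priorities)
Conditions: I2, PPh3, imidazole, CH2Cl2, 0 °C → rt
Reagents that add atoms: iodine, II
Why: Appel-type iodination (PPh3/I2/imidazole) turns the primary alcohol into the iodide under neutral conditions before it can lactonise.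

**Step 11**
Reactants: 18 iodo ester; 15 (Z)-alkenyl iodide
Product: 20 methyl (3R,6Z,10E)-13-[(2S,3S)-3-({[tert-butyl(diphenyl)silyl]oxy}methyl)-3-methyloxiran-2-yl]-3,11-dimethyl-7-[(trimethylsilyl)methyl]trideca-6,10-dienoate, via alkylzinc iodide 19 (not isolated)
Conditions: 18, Zn dust (activated with BrCH2CH2Br and Me3SiCl), LiCl, THF, 40 °C; then 15, Pd(dppf)Cl2 (cat.), THF–N,N-dimethylacetamide, rt → 40 °C
Reagents that add atoms: none
Why: Zinc insertion into the primary C–I bond and Negishi cross-coupling with the alkenyl iodide form C9–C11 with retention of the alkene geometry, the ester, epoxide and allylsilane being tolerated by the organozinc and the dppf ligand limiting β-hydride elimination.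

**Step 12**
Reactants: 20 epoxy polyene allylsilane
Product: 21 methyl (13R)-18-{[tert-butyl(diphenyl)silyl]oxy}-3β-hydroxylabd-8(17)-en-15-oate (5α-H, 9α-H, 10β-CH3, 4α-CH2OSi, 4β-CH3)
Conditions: MeAlCl2 (2.5 equiv), CH2Cl2, −78 °C; Et3N–MeOH quench, aq. potassium sodium tartrate
Reagents that add atoms: none
Why: MeAlCl2 binds the epoxide oxygen, C5 of the E C5=C10 alkene attacks C4 from the side opposite the departing oxygen, C9 of the allylsilane attacks the developing C10 cation, and the β-silyl cation at C8 loses Me3Si to chloride, leaving C8=C17. The closest known reaction type is the Lewis-acid-promoted, epoxide-initiated cation–olefin bicyclization ended by an allylsilane (a biomimetic epoxy-polyene cyclization in the Stork–Eschenmoser sense). Ring A closes by 6-endo attack of the alkene on the activated epoxide (C4–C5) and ring B by 6-endo attack of the allylsilane on C10 (C9–C10), both through chair transition states. C4 is set by inversion at the E-configured epoxide (CH2OSi trans to the chain becomes equatorial 4α, CH3 becomes axial 4β), C5 and C10 by anti addition across the E alkene (trans fusion, 5α-H, 10β-CH3), C9 by the allylsilane geometry (C11 trans to C7, hence equatorial side chain and 9α-H), and the absolute sense of the whole array by the (S)-configured C3, which stays as the equatorial 3β-oxygen. The step needs bicyclization to outrun hydride shift of the inductively deactivated epoxide and a single alkene position; the nucleophilic allylsilane terminator, the non-participating bulky silyl ether and the low temperature are there for that.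

**Step 13**
Reactants: 21 3β-alcohol
Product: 22 methyl (13R)-18-{[tert-butyl(diphenyl)silyl]oxy}-3β-[(1H-imidazol-1-ylcarbonothioyl)oxy]labd-8(17)-en-15-oate
Conditions: 1,1′-thiocarbonyldiimidazole, DMAP (cat.), ClCH2CH2Cl, 80 °C
Reagents that add atoms: 1,1′-thiocarbonyldiimidazole, S=C(n1ccnc1)n1ccnc1
Why: Thioacylation of the equatorial 3β-alcohol with thiocarbonyldiimidazole (first stage of the Barton–McCombie deoxygenation) runs under neutral conditions, which avoids ester enolisation and silyl migration from O18 to O3.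

**Step 14**
Reactants: 22 imidazolyl thionocarbonate
Product: 23 methyl (13R)-18-{[tert-butyl(diphenyl)silyl]oxy}labd-8(17)-en-15-oate
Conditions: Bu3SnH, AIBN (cat.), toluene, 110 °C
Reagents that add atoms: none
Why: Barton–McCombie radical deoxygenation: stannyl radical addition to the thiocarbonyl group, β-scission to the secondary C3 radical and hydrogen transfer from Bu3SnH remove the C3 oxygen without touching the exocyclic alkene or any stereocentre.

**Step 15**
Reactants: 23 silyl ether ester
Product: 24 methyl (13R)-18-hydroxylabd-8(17)-en-15-oate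
Conditions: Bu4NF, THF, 45 °C; aq. NH4Cl work-up
Reagents that add atoms: none
Why: Fluoride-induced Si–O cleavage frees the primary C18 alcohol, gentle warming compensating for the neopentyl position.

**Step 16**
Reactants: 24 hydroxy ester
Product: 25 (13R)-18-hydroxylabd-8(17)-en-15-oic acid
Conditions: LiOH, THF–MeOH–H2O, rt; then 1 M HCl to pH 3, 0 °C
Reagents that add atoms: lithium hydroxide (hydroxide oxygen), [Li+].[OH-]
Why: Saponification of the unhindered methyl ester followed by cold acidification gives the acid without risk to the exocyclic alkene or to C13, which is not α to the carbonyl.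

**Step 17**
Reactants: 25 hydroxy acid
Product: 27 (13R)-18-acetoxylabd-8(17)-en-15-oic acid (target), via mixed acetic anhydride 26 (not isolated)
Conditions: Ac2O, pyridine, DMAP (cat.), CH2Cl2, 0 °C → rt; then H2O–THF, rt
Reagents that add atoms: acetic anhydride, CC(=O)OC(C)=O
Why: DMAP-catalysed acetylation esterifies the C18 alcohol, and the mixed anhydride formed at C15 is hydrolysed again in the aqueous quench, so the acid is returned free.

**Compound list**

1 | geranyl acetate, (2E)-3,7-dimethylocta-2,6-dien-1-yl acetate | CC(C)=CCC/C(C)=C/COC(C)=O | starting material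
2 | (2E,6E)-8-hydroxy-3,7-dimethylocta-2,6-dien-1-yl acetate | OC/C(C)=C/CC/C(C)=C/COC(C)=O | intermediate
3 | (2E)-5-[(2S,3S)-3-(hydroxymethyl)-3-methyloxiran-2-yl]-3-methylpent-2-en-1-yl acetate | CC(=O)OC/C=C(C)/CC[C@@H]1O[C@@]1(C)CO | intermediate
4 | (2E)-5-[(2S,3S)-3-({[tert-butyl(diphenyl)silyl]oxy}methyl)-3-methyloxiran-2-yl]-3-methylpent-2-en-1-yl acetate | CC(=O)OC/C=C(C)/CC[C@@H]1O[C@@]1(C)CO[Si](c1ccccc1)(c1ccccc1)C(C)(C)C | intermediate
5 | (2E)-5-[(2S,3S)-3-({[tert-butyl(diphenyl)silyl]oxy}methyl)-3-methyloxiran-2-yl]-3-methylpent-2-en-1-ol | OC/C=C(C)/CC[C@@H]1O[C@@]1(C)CO[Si](c1ccccc1)(c1ccccc1)C(C)(C)C | intermediate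
6 | methanesulfonate of 5 | CS(=O)(=O)OC/C=C(C)/CC[C@@H]1O[C@@]1(C)CO[Si](c1ccccc1)(c1ccccc1)C(C)(C)C | intermediate
7 | tert-butyl({(2S,3S)-3-[(3E)-5-bromo-3-methylpent-3-en-1-yl]-2-methyloxiran-2-yl}methoxy)diphenylsilane | BrC/C=C(C)/CC[C@@H]1O[C@@]1(C)CO[Si](c1ccccc1)(c1ccccc1)C(C)(C)C | intermediate
8 | 1-(trimethylsilyl)propyne | CC#C[Si](C)(C)C | starting material
9 | 3-(trimethylsilyl)prop-2-yn-1-yllithium | [Li]CC#C[Si](C)(C)C | intermediate
10 | tert-butyl({(2S,3S)-2-methyl-3-[(3E)-3-methyl-8-(trimethylsilyl)oct-3-en-7-yn-1-yl]oxiran-2-yl}methoxy)diphenylsilane | C[Si](C)(C)C#CCC/C=C(C)/CC[C@@H]1O[C@@]1(C)CO[Si](c1ccccc1)(c1ccccc1)C(C)(C)C | intermediate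
11 | tert-butyl({(2S,3S)-2-methyl-3-[(3E)-3-methyloct-3-en-7-yn-1-yl]oxiran-2-yl}methoxy)diphenylsilane | C#CCC/C=C(C)/CC[C@@H]1O[C@@]1(C)CO[Si](c1ccccc1)(c1ccccc1)C(C)(C)C | intermediate
12 | (trimethylsilyl)methylmagnesium chloride | C[Si](C)(C)C[Mg]Cl | starting material
13 | (trimethylsilyl)methylcopper (magnesium halide complex) | C[Si](C)(C)C[Cu] | intermediate
14 | (Z)-alkenylcopper from syn-addition of 13 to 11 (Cu on C9, cis to CH2SiMe3) | [Cu]/C=C(C[Si](C)(C)C)/CC/C=C(C)/CC[C@@H]1O[C@@]1(C)CO[Si](c1ccccc1)(c1ccccc1)C(C)(C)C | intermediate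
15 | tert-butyl({(2S,3S)-3-[(3E,7Z)-8-iodo-3-methyl-7-[(trimethylsilyl)methyl]octa-3,7-dien-1-yl]-2-methyloxiran-2-yl}methoxy)diphenylsilane | I/C=C(C[Si](C)(C)C)/CC/C=C(C)/CC[C@@H]1O[C@@]1(C)CO[Si](c1ccccc1)(c1ccccc1)C(C)(C)C | intermediate
16 | methyl hydrogen (R)-3-methylglutarate | OC(=O)C[C@@H](C)CC(=O)OC | starting material
17 | methyl (R)-5-hydroxy-3-methylpentanoate | OCC[C@@H](C)CC(=O)OC | intermediate
18 | methyl (S)-5-iodo-3-methylpentanoate | ICC[C@@H](C)CC(=O)OC | intermediate
19 | [(S)-5-methoxy-3-methyl-5-oxopentyl]zinc iodide | I[Zn]CC[C@@H](C)CC(=O)OC | intermediate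
20 | methyl (3R,6Z,10E)-13-[(2S,3S)-3-({[tert-butyl(diphenyl)silyl]oxy}methyl)-3-methyloxiran-2-yl]-3,11-dimethyl-7-[(trimethylsilyl)methyl]trideca-6,10-dienoate | COC(=O)C[C@H](C)CC/C=C(C[Si](C)(C)C)/CC/C=C(C)/CC[C@@H]1O[C@@]1(C)CO[Si](c1ccccc1)(c1ccccc1)C(C)(C)C | intermediate
21 | methyl (13R)-18-{[tert-butyl(diphenyl)silyl]oxy}-3β-hydroxylabd-8(17)-en-15-oate | C=C1CC[C@H]2[C@](C)(CO[Si](c3ccccc3)(c3ccccc3)C(C)(C)C)[C@@H](O)CC[C@]2(C)[C@H]1CC[C@@H](C)CC(=O)OC | intermediate
22 | methyl (13R)-18-{[tert-butyl(diphenyl)silyl]oxy}-3β-[(1H-imidazol-1-ylcarbonothioyl)oxy]labd-8(17)-en-15-oate | C=C1CC[C@H]2[C@](C)(CO[Si](c3ccccc3)(c3ccccc3)C(C)(C)C)[C@@H](OC(=S)n3ccnc3)CC[C@]2(C)[C@H]1CC[C@@H](C)CC(=O)OC | intermediate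
23 | methyl (13R)-18-{[tert-butyl(diphenyl)silyl]oxy}labd-8(17)-en-15-oate | C=C1CC[C@H]2[C@](C)(CO[Si](c3ccccc3)(c3ccccc3)C(C)(C)C)CCC[C@]2(C)[C@H]1CC[C@@H](C)CC(=O)OC | intermediate
24 | methyl (13R)-18-hydroxylabd-8(17)-en-15-oate | C=C1CC[C@H]2[C@](C)(CO)CCC[C@]2(C)[C@H]1CC[C@@H](C)CC(=O)OC | intermediate
25 | (13R)-18-hydroxylabd-8(17)-en-15-oic acid | C=C1CC[C@H]2[C@](C)(CO)CCC[C@]2(C)[C@H]1CC[C@@H](C)CC(=O)O | intermediate
26 | (13R)-18-acetoxylabd-8(17)-en-15-oic acetic anhydride | C=C1CC[C@H]2[C@](C)(COC(C)=O)CCC[C@]2(C)[C@H]1CC[C@@H](C)CC(=O)OC(C)=O | intermediate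
27 | (13R)-18-acetoxylabd-8(17)-en-15-oic acid, CNP0346003.2 | C=C1CC[C@H]2[C@](C)(COC(C)=O)CCC[C@]2(C)[C@H]1CC[C@@H](C)CC(=O)O | target

**Step count and risks**

Total step count: 17. Longest linear sequence: 15 steps (geranyl acetate 1 to target 27, steps 1–8 and 11–17).

The three steps most likely to fail:

Step 12 (key step). The Lewis-acid-bound epoxide may ionise faster than the C5=C10 alkene can take part, because the C18 oxygen withdraws electron density from C4. The result would be hydride shift or chloride capture at the epoxide, or arrest after closure of ring A. The fallback leaves the cationic manifold; it sets out from alkyne 11 and comes back at 21. Methylcupration of 11 (MeMgBr, CuBr·SMe2, Et2O–Me2S, −25 °C) should give the (E)-alkenylcopper F1 and, after iodine, the iodide tert-butyl({(2S,3S)-3-[(3E,7E)-8-iodo-3,7-dimethylocta-3,7-dien-1-yl]-2-methyloxiran-2-yl}methoxy)diphenylsilane F2. Negishi coupling of F2 with alkylzinc 19 under the conditions of step 11 should give the methyl-terminated epoxy polyene methyl (3R,6E,10E)-13-[(2S,3S)-3-({[tert-butyl(diphenyl)silyl]oxy}methyl)-3-methyloxiran-2-yl]-3,7,11-trimethyltrideca-6,10-dienoate F3. Cp2TiCl (trivalent titanium, made from Cp2TiCl2 and Mn dust, THF, rt) then opens the epoxide homolytically to the tertiary C4 radical, which the neighbouring oxygen does not penalise. Two 6-endo radical closures follow through the same chair folding, and the tertiary C8 radical is trapped by a second Cp2TiCl and loses a β-hydrogen from the C17 methyl group, giving the exocyclic alkene and, after aqueous work-up, 21. In this variant C4 is set by the preference of CH2OSi for the equatorial position and not by inversion, so a C4 epimer may have to be separated.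

Step 8. The silylmethylcopper reagent may add too slowly to the alkyne, so that metalation of the alkyne and opening of the epoxide by magnesium halide compete over the long reaction time. The fallback brings in C17 by cross-coupling instead of carbometalation; it sets out from bromide 7 and comes back at 20. Alkylation of dimethyl (2-oxopropyl)phosphonate at its terminal methyl group (NaH, then n-BuLi, THF, 0 °C) with 7 should give the β-ketophosphonate dimethyl {(5E)-8-[(2S,3S)-3-({[tert-butyl(diphenyl)silyl]oxy}methyl)-3-methyloxiran-2-yl]-6-methyl-2-oxooct-5-en-1-yl}phosphonate F4. Oxidation of alcohol 17 with Dess–Martin periodinane gives methyl (R)-3-methyl-5-oxopentanoate F5. Horner–Wadsworth–Emmons reaction of F4 with F5 (LiCl, i-Pr2NEt, MeCN) should give the (E)-enone methyl (3R,5E,10E)-13-[(2S,3S)-3-({[tert-butyl(diphenyl)silyl]oxy}methyl)-3-methyloxiran-2-yl]-3,11-dimethyl-7-oxotrideca-5,10-dienoate F6. 1,4-Hydrosilylation through the s-cis enone (Et3SiH, RhCl(PPh3)3 cat.) should give the (Z)-triethylsilyl enol ether F7 with oxygen cis to C11. CsF and PhNTf2 in 1,2-dimethoxyethane convert it into the (Z)-enol triflate F8. Pd(PPh3)4-catalysed Kumada–Corriu coupling of F8 with 12 (Et2O, 0 °C → rt) replaces the triflate by CH2SiMe3 with retention and gives 20.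

Step 13. Thioacylation of the hindered, neopentyl-type 3β-hydroxyl flanked by the silyloxymethyl group may stall, and forcing it may bring on silyl migration from O18 to O3. The fallback removes the oxygen through the ketone instead of through a radical; it sets out from 21 and comes back at 23. Oxidation with Dess–Martin periodinane (NaHCO3, CH2Cl2) should give methyl (13R)-18-{[tert-butyl(diphenyl)silyl]oxy}-3-oxolabd-8(17)-en-15-oate F9, which cannot eliminate the β-silyloxy group because C4 is quaternary. Condensation with TsNHNH2 (EtOH, cat. AcOH, 60 °C) gives the tosylhydrazone F10. Caglioti-type reduction (catecholborane, CHCl3, 0 °C; then NaOAc, reflux) should deliver the C3 methylene compound 23.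

**Further compounds**

F1 | step 12 | (E)-alkenylcopper from syn-addition of methylcopper to 11 (Cu on C9, cis to CH3) | [Cu]/C=C(C)/CC/C=C(C)/CC[C@@H]1O[C@@]1(C)CO[Si](c1ccccc1)(c1ccccc1)C(C)(C)C
F2 | step 12 | tert-butyl({(2S,3S)-3-[(3E,7E)-8-iodo-3,7-dimethylocta-3,7-dien-1-yl]-2-methyloxiran-2-yl}methoxy)diphenylsilane | I/C=C(C)/CC/C=C(C)/CC[C@@H]1O[C@@]1(C)CO[Si](c1ccccc1)(c1ccccc1)C(C)(C)C
F3 | step 12 | methyl (3R,6E,10E)-13-[(2S,3S)-3-({[tert-butyl(diphenyl)silyl]oxy}methyl)-3-methyloxiran-2-yl]-3,7,11-trimethyltrideca-6,10-dienoate | COC(=O)C[C@H](C)CC/C=C(C)/CC/C=C(C)/CC[C@@H]1O[C@@]1(C)CO[Si](c1ccccc1)(c1ccccc1)C(C)(C)C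
F4 | step 8 | dimethyl {(5E)-8-[(2S,3S)-3-({[tert-butyl(diphenyl)silyl]oxy}methyl)-3-methyloxiran-2-yl]-6-methyl-2-oxooct-5-en-1-yl}phosphonate | COP(=O)(OC)CC(=O)CC/C=C(C)/CC[C@@H]1O[C@@]1(C)CO[Si](c1ccccc1)(c1ccccc1)C(C)(C)C
F5 | step 8 | methyl (R)-3-methyl-5-oxopentanoate | O=CC[C@@H](C)CC(=O)OC
F6 | step 8 | methyl (3R,5E,10E)-13-[(2S,3S)-3-({[tert-butyl(diphenyl)silyl]oxy}methyl)-3-methyloxiran-2-yl]-3,11-dimethyl-7-oxotrideca-5,10-dienoate | COC(=O)C[C@H](C)C/C=C/C(=O)CC/C=C(C)/CC[C@@H]1O[C@@]1(C)CO[Si](c1ccccc1)(c1ccccc1)C(C)(C)C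
F7 | step 8 | methyl (3R,6Z,10E)-13-[(2S,3S)-3-({[tert-butyl(diphenyl)silyl]oxy}methyl)-3-methyloxiran-2-yl]-3,11-dimethyl-7-[(triethylsilyl)oxy]trideca-6,10-dienoate | COC(=O)C[C@H](C)CC/C=C(O[Si](CC)(CC)CC)/CC/C=C(C)/CC[C@@H]1O[C@@]1(C)CO[Si](c1ccccc1)(c1ccccc1)C(C)(C)C
F8 | step 8 | methyl (3R,6Z,10E)-13-[(2S,3S)-3-({[tert-butyl(diphenyl)silyl]oxy}methyl)-3-methyloxiran-2-yl]-3,11-dimethyl-7-{[(trifluoromethyl)sulfonyl]oxy}trideca-6,10-dienoate | COC(=O)C[C@H](C)CC/C=C(OS(=O)(=O)C(F)(F)F)/CC/C=C(C)/CC[C@@H]1O[C@@]1(C)CO[Si](c1ccccc1)(c1ccccc1)C(C)(C)C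
F9 | step 13 | methyl (13R)-18-{[tert-butyl(diphenyl)silyl]oxy}-3-oxolabd-8(17)-en-15-oate | C=C1CC[C@H]2[C@](C)(CO[Si](c3ccccc3)(c3ccccc3)C(C)(C)C)C(=O)CC[C@]2(C)[C@H]1CC[C@@H](C)CC(=O)OC
F10 | step 13 | 4-methylbenzenesulfonylhydrazone of F9 | C=C1CC[C@H]2[C@](C)(CO[Si](c3ccccc3)(c3ccccc3)C(C)(C)C)C(=NNS(=O)(=O)c3ccc(C)cc3)CC[C@]2(C)[C@H]1CC[C@@H](C)CC(=O)OC
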